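**Retrosynthetic overview**
1. Target ⇐ 1β,2β-epoxy-3-ketone ⇐ ring A 1-en-3-one. Ring A and the 19,10-lactone come from a tandem intramolecular Michael (C4–C5)/aldol (C3–C4) reaction of a C10 propionate that carries a 3-oxopropyl arm.
2. That arm and the C10 carbinol come from the key intermolecular carbonyl allylation (C1–C10 bond): tricyclic B/C/D ketone (fragment 1) + allyl nucleophile (fragment 2, C1–C3).
3. Ring B (C9–C10) ⇐ intramolecular Stetter reaction on a bicyclo[3.2.1]octenone; ring D (C13–C16) ⇐ gold-catalysed silyl enol ether/alkyne cyclisation.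
4. Quaternary C8 ⇐ Ireland–Claisen rearrangement, with chirality relayed from a CBS-derived cyclohexenol made from 3-ethoxycyclohexenone.
5. Ring order: C, D, B, then A together with the lactone.

Convention (assumed): gibberellane numbering throughout (ring A C1–C5/C10; ring B C5, C6, C8–C10; ring C C8, C9, C11–C14; ring D C8, C13–C16; C17 methylene, C18 methyl, C19 lactone carbonyl, C7 carboxyl); β is the face of H-5, H-9 and C15, α the face of the lactone bridge and C14; TMSE = 2-(trimethylsilyl)ethyl.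

**Route**

Step 1
Reactants: 1 3-ethoxycyclohex-2-en-1-one; 2 3-bromo-1-(trimethylsilyl)prop-1-yne
Product: 5 3-[3-(trimethylsilyl)prop-2-yn-1-yl]cyclohex-2-en-1-one, via Grignard reagent 3 (not isolated), via ethoxy carbinol 4 (not isolated)
Conditions: Mg, HgCl2 (cat.), Et2O, 0 °C; add 1, −20 → 0 °C; then 1 M HCl, 0 °C
Reagents that add atoms: water, O
Why: Stork–Danheiser sequence in which the silyl-stabilised allenyl/propargyl Grignard adds 1,2 to the vinylogous ester (SE2′, giving the homopropargyl adduct) and acid unmasks the transposed enone; no stereocentre is formed.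

Step 2
Reactants: 5 3-[3-(trimethylsilyl)prop-2-yn-1-yl]cyclohex-2-en-1-one
Product: 6 (R)-3-[3-(trimethylsilyl)prop-2-yn-1-yl]cyclohex-2-en-1-ol
Conditions: (S)-Me-CBS oxazaborolidine (0.15 equiv), catecholborane, toluene, −78 °C; aqueous work-up
Reagents that add atoms: none
Why: CBS reduction in which the alkenyl arm acts as the large group, so the (S)-catalyst gives the (R)-carbinol (C11), the stereocentre that later relays chirality to C8.

Step 3
Reactants: 7 methyl 4,4-dimethoxybutanoate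
Product: 8 4,4-dimethoxybutanoic acid
Conditions: LiOH, THF/H2O, 0 °C → rt; cold 1 M HCl to pH 4, immediate extraction
Reagents that add atoms: lithium hydroxide, [Li+].[OH-]
Why: Ester saponification under basic conditions that leave the dimethyl acetal untouched.

Step 4
Reactants: 6 (R)-3-[3-(trimethylsilyl)prop-2-yn-1-yl]cyclohex-2-en-1-ol; 8 4,4-dimethoxybutanoic acid
Product: 9 (R)-3-[3-(trimethylsilyl)prop-2-yn-1-yl]cyclohex-2-en-1-yl 4,4-dimethoxybutanoate
Conditions: DCC, DMAP (cat.), CH2Cl2, 0 °C → rt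
Reagents that add atoms: none
Why: Steglich esterification of the secondary allylic alcohol with retention at the carbinol carbon.

Step 5
Reactants: 9 (R)-3-[3-(trimethylsilyl)prop-2-yn-1-yl]cyclohex-2-en-1-yl 4,4-dimethoxybutanoate
Product: 12 4,4-dimethoxy-2-[(1R)-1-(prop-2-yn-1-yl)cyclohex-2-en-1-yl]butanoic acid (C6 epimers), via silyl ketene acetal 10 (not isolated), via silyl ester 11 (not isolated)
Conditions: LiN(i-Pr)2, TMSCl/Et3N, THF, −78 °C → rt → 60 °C; then 1 M NaOH, MeOH, rt; cold HCl to pH 4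
Reagents that add atoms: none
Why: Ireland–Claisen [3,3]-rearrangement, suprafacial across the allyl unit, so the C6–C8 bond forms on the ring face the C11 oxygen occupied and the quaternary C8 is set (R), while the basic methanolic work-up also removes the alkynyl silyl group; the C6 epimer mixture is erased in step 16.

Step 6
Reactants: 12 4,4-dimethoxy-2-[(1R)-1-(prop-2-yn-1-yl)cyclohex-2-en-1-yl]butanoic acid (C6 epimers)
Product: 13 2-(trimethylsilyl)ethyl 4,4-dimethoxy-2-[(1R)-1-(prop-2-yn-1-yl)cyclohex-2-en-1-yl]butanoate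
Conditions: TMSCH2CH2OH, DCC, DMAP, CH2Cl2, rt
Reagents that add atoms: 2-(trimethylsilyl)ethanol, C[Si](C)(C)CCO
Why: Steglich esterification installing a fluoride-labile ester, so the C7 acid can later be freed without hydroxide.

Step 7
Reactants: 13 2-(trimethylsilyl)ethyl 4,4-dimethoxy-2-[(1R)-1-(prop-2-yn-1-yl)cyclohex-2-en-1-yl]butanoate
Product: 14 2-(trimethylsilyl)ethyl 4,4-dimethoxy-2-[(1R)-4-oxo-1-(prop-2-yn-1-yl)cyclohex-2-en-1-yl]butanoate
Conditions: Rh2(cap)4 (cap = caprolactamate, 1 mol%), t-BuOOH (70% aq.), K2CO3, CH2Cl2, rt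
Reagents that add atoms: tert-butyl hydroperoxide, CC(C)(C)OO
Why: Radical allylic C–H oxidation at C12, the only allylic methylene (the other allylic carbon, C8, is quaternary), giving the 4,4-disubstituted cyclohexenone.

Step 8
Reactants: 14 2-(trimethylsilyl)ethyl 4,4-dimethoxy-2-[(1R)-4-oxo-1-(prop-2-yn-1-yl)cyclohex-2-en-1-yl]butanoate
Product: 16 cross-conjugated TBS dienol ether of 14 (C12–OTBS; C12=C13; C9=C11), via lithium dienolate 15 (not isolated)
Conditions: LiN(SiMe3)2 (1.1 equiv), THF, −78 °C; then TBSOTf, −78 °C; Et3N quench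
Reagents that add atoms: tert-butyldimethylsilyl triflate, CC(C)(C)[Si](C)(C)OS(=O)(=O)C(F)(F)F
Why: Kinetic enolisation/O-silylation in which only C13 can be deprotonated (no γ-hydrogen because C8 is quaternary) and the amide base is too weak to metalate the alkyne or the hindered ester.

Step 9
Reactants: 16 cross-conjugated TBS dienol ether of 14
Product: 17 bicyclo[3.2.1]octenone ester (C12 ketone; C9=C11; 16-methylene; C8 bears CH(CO2TMSE)CH2CH(OMe)2)
Conditions: Ph3PAuCl (5 mol%), AgBF4 (5 mol%), toluene/MeOH 10:1, rt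
Reagents that add atoms: none
Why: Gold-catalysed 5-exo-dig carbocyclisation (Conia-ene type) of the silyl enol ether onto the alkyne forms C13–C16 and the exocyclic methylene of ring D; the bridge can only close on the face of C8 that carries the propargyl arm, so C13 follows from C8.

Step 10
Reactants: 17 bicyclo[3.2.1]octenone ester (dimethyl acetal)
Product: 18 bicyclo[3.2.1]octenone aldehyde (C10 = CHO)
Conditions: PPTS, acetone/H2O 10:1, 45 °C
Reagents that add atoms: water, O
Why: Mild acid-catalysed acetal hydrolysis that leaves the exocyclic alkene and the TMSE ester intact.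

Step 11
Reactants: 18 bicyclo[3.2.1]octenone aldehyde
Product: 19 tricyclic B/C/D 10,12-diketone TMSE ester (H-9β; 16-methylene; C6 epimers)
Conditions: 2-(pentafluorophenyl)-6,7-dihydro-5H-pyrrolo[2,1-c][1,2,4]triazolium tetrafluoroborate (20 mol%), i-Pr2NEt, toluene, 40 °C
Reagents that add atoms: none
Why: Intramolecular Stetter reaction (carbene umpolung, 5-exo) in which the C10 acyl anion equivalent can reach the enone β-carbon C9 only from the exo face it is tethered to, closing ring B cis-fused with H-9 as in the target.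

Step 12
Reactants: 19 tricyclic B/C/D 10,12-diketone TMSE ester
Product: 20 12α-hydroxy-10-ketone TMSE ester
Conditions: LiBH(s-Bu)3 (1.05 equiv), THF, −78 °C; H2O
Reagents that add atoms: none
Why: Chemo- and stereoselective hydride reduction in which the bulky borohydride takes the six-ring C12 ketone ahead of the cyclopentanone C10 and enters from the β face because the syn-axial C9–C10 bond screens the α face, giving the axial 12α-alcohol.

Step 13
Reactants: 20 12α-hydroxy-10-ketone TMSE ester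
Product: 21 12α-OTBS 10-ketone TMSE ester (fragment 1)
Conditions: TBSOTf, 2,6-lutidine, CH2Cl2, −78 → 0 °C
Reagents that add atoms: tert-butyldimethylsilyl triflate, CC(C)(C)[Si](C)(C)OS(=O)(=O)C(F)(F)F
Why: Silylation of the hindered secondary alcohol, which traps the open hydroxy ketone even if 20 rests partly as its 10,12-hemiketal.

Step 14
Reactants: 21 12α-OTBS 10-ketone TMSE ester (fragment 1); 22 allylmagnesium bromide (fragment 2)
Product: 23 10β-allyl-10α-hydroxy 12α-OTBS TMSE ester
Conditions: CeCl3, THF, −78 °C; CH2=CHCH2MgBr (1.2 equiv); aq. NH4Cl at −78 °C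
Reagents that add atoms: none
Why: Key intermolecular carbonyl allylation forming C1–C10, in which the allyl nucleophile attacks the cyclopentanone from the convex β face (the α face is covered by ring C and the 12α-silyloxy group), giving the 10α tertiary alcohol while the cerium salt suppresses enolisation and ester attack.

Step 15
Reactants: 23 10β-allyl-10α-hydroxy 12α-OTBS TMSE ester
Product: 25 6-phenylselanyl derivative of 23, via dilithium alkoxide enolate 24 (not isolated)
Conditions: LiN(i-Pr)2 (2.3 equiv), THF, −78 °C; PhSeBr (1.05 equiv), −78 °C; H2O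
Reagents that add atoms: phenylselenenyl bromide, Br[Se]c1ccccc1
Why: α-Selenenylation of the C6 ester enolate, which at −78 °C is far faster than addition of the selenium electrophile to the alkenes.

Step 16
Reactants: 25 6-phenylselanyl derivative of 23
Product: 27 10β-allyl-10α-hydroxy-5-ene TMSE ester (C5=C6 enoate), via selenoxide 26 (not isolated)
Conditions: 30% H2O2, pyridine, CH2Cl2, 0 °C → rt
Reagents that add atoms: none
Why: Selenoxide syn-elimination that can only use the C5 hydrogens (C8 is quaternary), giving the C5=C6 enoate regiospecifically and removing the C6 stereocentre.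

Step 17
Reactants: 27 10β-allyl-10α-hydroxy-5-ene TMSE ester; 28 propionyl chloride
Product: 30 10α-propionyloxy-10β-allyl-5-ene TMSE ester, via lithium alkoxide 29 (not isolated)
Conditions: LiN(SiMe3)2, THF, −78 °C; then EtCOCl, −78 → 0 °C
Reagents that add atoms: none
Why: O-Acylation of the pre-formed tertiary alkoxide installs the propionate that supplies C4, C18 and C19, avoiding acid that would ionise the tertiary allylic alcohol.

Step 18
Reactants: 30 10α-propionyloxy-10β-allyl-5-ene TMSE ester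
Product: 32 10β-(3-hydroxypropyl) 10α-propionate (C3 primary alcohol), via alkylborane 31 (not isolated)
Conditions: Sia2BH (from BH3·THF + 2-methylbut-2-ene), THF, 0 °C; then 30% H2O2, aq. NaOAc, 0 °C → rt
Reagents that add atoms: hydrogen peroxide, OO
Why: Anti-Markovnikov hydroboration–oxidation, chemoselective because disiamylborane reacts with the monosubstituted vinyl group much faster than with the hindered 1,1-disubstituted C16 methylene or the electron-poor enoate.

Step 19
Reactants: 32 10β-(3-hydroxypropyl) 10α-propionate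
Product: 33 10β-(3-oxopropyl) 10α-propionate (C3 aldehyde)
Conditions: Dess–Martin periodinane, NaHCO3, CH2Cl2, 0 °C → rt
Reagents that add atoms: none
Why: Dess–Martin oxidation of the primary alcohol to the aldehyde under buffered, non-epimerising conditions.

Step 20
Reactants: 33 10β-(3-oxopropyl) 10α-propionate
Product: 35 pentacyclic 3-hydroxy-19,10-lactone (12α-OTBS; 7-TMSE ester; C3 epimers), via Michael adduct 34 (not isolated)
Conditions: KH (2.2 equiv), THF/DMF, −20 → 0 °C; AcOH quench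
Reagents that add atoms: none
Why: Tandem intramolecular Michael–aldol reaction (a tactic with precedent in gibberellin synthesis) in which the propionate enolate, delivered through the 10α oxygen, adds to C5 on the α face (cis-fused γ-lactone, H-5β) and the lactone enolate then closes ring A on the C3 aldehyde, which is geometrically possible only with C18 β; C6 equilibrates to the ester trans to C4.

Step 21
Reactants: 35 pentacyclic 3-hydroxy-19,10-lactone
Product: 37 3-oxo-1-ene lactone (12α-OTBS; 7-TMSE ester), via 3-ketone 36 (not isolated)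
Conditions: IBX (4 equiv), DMSO, 70 °C
Reagents that add atoms: none
Why: IBX oxidation of the alcohol followed by IBX dehydrogenation of the ketone, which can only desaturate C1–C2 because C4 is quaternary.

Step 22
Reactants: 37 3-oxo-1-ene lactone (12α-OTBS; 7-TMSE ester)
Product: 38 12α-hydroxy-3-oxo-1-ene 7-oic acid
Conditions: n-Bu4NF, THF, 0 → 40 °C; dilute HCl work-up
Reagents that add atoms: none
Why: Fluoride-induced cleavage of the silyl ether and fragmentation of the 2-silylethyl ester, done at the robust enone stage so that no deprotection follows the base-sensitive β-hydroxy ketone.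

Step 23
Reactants: 38 12α-hydroxy-3-oxo-1-ene 7-oic acid
Product: 39 1β,2β-epoxy-12α-hydroxy-3-oxo 7-oic acid
Conditions: 30% H2O2, NaOH (2.2 equiv), MeOH/H2O, −10 → 0 °C; HCl to pH 3
Reagents that add atoms: hydrogen peroxide, OO
Why: Weitz–Scheffer nucleophilic epoxidation in which hydroperoxide adds to C1 from the β face (the α face is blocked by the lactone bridge), giving the 1β,2β-epoxide.

Step 24
Reactants: 39 1β,2β-epoxy-12α-hydroxy-3-oxo 7-oic acid
Product: 40 target CNP0259985.1 (1β,12α-dihydroxy-3-oxo C19-gibberellin 19,10-lactone 7-oic acid)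
Conditions: SmI2 (4 equiv), THF/MeOH, −78 °C
Reagents that add atoms: none
Why: Reductive opening of the α,β-epoxy ketone, in which electron transfer cleaves only the C2–O bond so the C1–O bond and its β configuration are retained, and cold protonation of the samarium enolate prevents β-elimination.

**Compound list**
1 | 3-ethoxycyclohex-2-en-1-one | CCOC1=CC(=O)CCC1 | starting material
2 | 3-bromo-1-(trimethylsilyl)prop-1-yne | C[Si](C)(C)C#CCBr | starting material
3 | [3-(trimethylsilyl)prop-2-yn-1-yl]magnesium bromide (propargyl/allenyl Grignard) | C[Si](C)(C)C#CC[Mg]Br | intermediate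
4 | 3-ethoxy-1-[3-(trimethylsilyl)prop-2-yn-1-yl]cyclohex-2-en-1-ol (racemic adduct) | CCOC1=CC(O)(CC#C[Si](C)(C)C)CCC1 | intermediate
5 | 3-[3-(trimethylsilyl)prop-2-yn-1-yl]cyclohex-2-en-1-one | C[Si](C)(C)C#CCC1=CC(=O)CCC1 | intermediate
6 | (R)-3-[3-(trimethylsilyl)prop-2-yn-1-yl]cyclohex-2-en-1-ol | O[C@H]1C=C(CC#C[Si](C)(C)C)CCC1 | intermediate
7 | methyl 4,4-dimethoxybutanoate | COC(=O)CCC(OC)OC | starting material
8 | 4,4-dimethoxybutanoic acid | OC(=O)CCC(OC)OC | intermediate
9 | (R)-3-[3-(trimethylsilyl)prop-2-yn-1-yl]cyclohex-2-en-1-yl 4,4-dimethoxybutanoate | COC(OC)CCC(=O)O[C@H]1C=C(CC#C[Si](C)(C)C)CCC1 | intermediate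
10 | trimethylsilyl ketene acetal of 9 | COC(OC)CC=C(O[Si](C)(C)C)O[C@H]1C=C(CC#C[Si](C)(C)C)CCC1 | intermediate
11 | trimethylsilyl ester of the rearranged acid (alkynyl TMS retained; C8 R; C6 epimers) | C[Si](C)(C)C#CC[C@]1(C=CCCC1)C(CC(OC)OC)C(=O)O[Si](C)(C)C | intermediate
12 | 4,4-dimethoxy-2-[(1R)-1-(prop-2-yn-1-yl)cyclohex-2-en-1-yl]butanoic acid (C6 epimers) | C#CC[C@]1(C=CCCC1)C(CC(OC)OC)C(=O)O | intermediate
13 | 2-(trimethylsilyl)ethyl 4,4-dimethoxy-2-[(1R)-1-(prop-2-yn-1-yl)cyclohex-2-en-1-yl]butanoate | C#CC[C@]1(C=CCCC1)C(CC(OC)OC)C(=O)OCC[Si](C)(C)C | intermediate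
14 | 2-(trimethylsilyl)ethyl 4,4-dimethoxy-2-[(1R)-4-oxo-1-(prop-2-yn-1-yl)cyclohex-2-en-1-yl]butanoate | C#CC[C@]1(C=CC(=O)CC1)C(CC(OC)OC)C(=O)OCC[Si](C)(C)C | intermediate
15 | lithium cross-conjugated dienolate of 14 | C#CC[C@]1(C=CC(O[Li])=CC1)C(CC(OC)OC)C(=O)OCC[Si](C)(C)C | intermediate
16 | cross-conjugated TBS dienol ether of 14 | C#CC[C@]1(C=CC(O[Si](C)(C)C(C)(C)C)=CC1)C(CC(OC)OC)C(=O)OCC[Si](C)(C)C | intermediate
17 | bicyclo[3.2.1]octenone ester (rings C/D; C12 ketone; C9=C11; 16-methylene; dimethyl acetal at C10) | C=C1C[C@@]2(C[C@H]1C(=O)C=C2)C(CC(OC)OC)C(=O)OCC[Si](C)(C)C | intermediate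
18 | bicyclo[3.2.1]octenone aldehyde (C10 = CHO) | C=C1C[C@@]2(C[C@H]1C(=O)C=C2)C(CC=O)C(=O)OCC[Si](C)(C)C | intermediate
19 | tricyclic B/C/D 10,12-diketone TMSE ester (H-9β; C6 epimers) | C=C1C[C@]23C[C@H]1C(=O)C[C@H]2C(=O)CC3C(=O)OCC[Si](C)(C)C | intermediate
20 | 12α-hydroxy-10-ketone TMSE ester | C=C1C[C@]23C[C@H]1[C@@H](O)C[C@H]2C(=O)CC3C(=O)OCC[Si](C)(C)C | intermediate
21 | 12α-OTBS 10-ketone TMSE ester (fragment 1) | C=C1C[C@]23C[C@H]1[C@@H](O[Si](C)(C)C(C)(C)C)C[C@H]2C(=O)CC3C(=O)OCC[Si](C)(C)C | intermediate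
22 | allylmagnesium bromide (fragment 2) | C=CC[Mg]Br | starting material
23 | 10β-allyl-10α-hydroxy 12α-OTBS TMSE ester | C=C1C[C@]23C[C@H]1[C@@H](O[Si](C)(C)C(C)(C)C)C[C@H]2[C@](O)(CC=C)CC3C(=O)OCC[Si](C)(C)C | intermediate
24 | dilithium alkoxide/ester enolate of 23 | C=C1C[C@]23C[C@H]1[C@@H](O[Si](C)(C)C(C)(C)C)C[C@H]2[C@](O[Li])(CC=C)CC3=C(O[Li])OCC[Si](C)(C)C | intermediate
25 | 6-phenylselanyl derivative of 23 (C6 epimers) | C=C1C[C@]23C[C@H]1[C@@H](O[Si](C)(C)C(C)(C)C)C[C@H]2[C@](O)(CC=C)CC3([Se]c4ccccc4)C(=O)OCC[Si](C)(C)C | intermediate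
26 | selenoxide of 25 | C=C1C[C@]23C[C@H]1[C@@H](O[Si](C)(C)C(C)(C)C)C[C@H]2[C@](O)(CC=C)CC3([Se](=O)c4ccccc4)C(=O)OCC[Si](C)(C)C | intermediate
27 | 10β-allyl-10α-hydroxy-5-ene TMSE ester | C=C1C[C@]23C[C@H]1[C@@H](O[Si](C)(C)C(C)(C)C)C[C@H]2[C@](O)(CC=C)C=C3C(=O)OCC[Si](C)(C)C | intermediate
28 | propionyl chloride | CCC(Cl)=O | starting material
29 | lithium alkoxide of 27 | C=C1C[C@]23C[C@H]1[C@@H](O[Si](C)(C)C(C)(C)C)C[C@H]2[C@](O[Li])(CC=C)C=C3C(=O)OCC[Si](C)(C)C | intermediate
30 | 10α-propionyloxy-10β-allyl-5-ene TMSE ester | C=C1C[C@]23C[C@H]1[C@@H](O[Si](C)(C)C(C)(C)C)C[C@H]2[C@](OC(=O)CC)(CC=C)C=C3C(=O)OCC[Si](C)(C)C | intermediate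
31 | C3 disiamylborane adduct of 30 | C=C1C[C@]23C[C@H]1[C@@H](O[Si](C)(C)C(C)(C)C)C[C@H]2[C@](OC(=O)CC)(CCCB(C(C)C(C)C)C(C)C(C)C)C=C3C(=O)OCC[Si](C)(C)C | intermediate
32 | 10β-(3-hydroxypropyl) 10α-propionate | C=C1C[C@]23C[C@H]1[C@@H](O[Si](C)(C)C(C)(C)C)C[C@H]2[C@](OC(=O)CC)(CCCO)C=C3C(=O)OCC[Si](C)(C)C | intermediate
33 | 10β-(3-oxopropyl) 10α-propionate | C=C1C[C@]23C[C@H]1[C@@H](O[Si](C)(C)C(C)(C)C)C[C@H]2[C@](OC(=O)CC)(CCC=O)C=C3C(=O)OCC[Si](C)(C)C | intermediate
34 | Michael adduct: 19,10-lactone with C4–H and 3-oxopropyl arm (C4/C6 unassigned) | C=C1C[C@]23C[C@H]1[C@@H](O[Si](C)(C)C(C)(C)C)C[C@H]2[C@@]4(CCC=O)OC(=O)C(C)[C@H]4C3C(=O)OCC[Si](C)(C)C | intermediate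
35 | pentacyclic 3-hydroxy-19,10-lactone (12α-OTBS; 7-TMSE ester; C3 epimers) | C=C1C[C@]23C[C@H]1[C@@H](O[Si](C)(C)C(C)(C)C)C[C@H]2[C@]12OC(=O)[C@](C)(C(O)CC1)[C@H]2[C@@H]3C(=O)OCC[Si](C)(C)C | intermediate
36 | 3-ketone of 35 | C=C1C[C@]23C[C@H]1[C@@H](O[Si](C)(C)C(C)(C)C)C[C@H]2[C@]12OC(=O)[C@](C)(C(=O)CC1)[C@H]2[C@@H]3C(=O)OCC[Si](C)(C)C | intermediate
37 | 3-oxo-1-ene lactone (12α-OTBS; 7-TMSE ester) | C=C1C[C@]23C[C@H]1[C@@H](O[Si](C)(C)C(C)(C)C)C[C@H]2[C@]12OC(=O)[C@](C)(C(=O)C=C1)[C@H]2[C@@H]3C(=O)OCC[Si](C)(C)C | intermediate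
38 | 12α-hydroxy-3-oxo-1-ene 7-oic acid | C=C1C[C@]23C[C@H]1[C@@H](O)C[C@H]2[C@]12OC(=O)[C@](C)(C(=O)C=C1)[C@H]2[C@@H]3C(=O)O | intermediate
39 | 1β,2β-epoxy-12α-hydroxy-3-oxo 7-oic acid | C=C1C[C@]23C[C@H]1[C@@H](O)C[C@H]2[C@]12OC(=O)[C@](C)(C(=O)[C@H]4O[C@H]41)[C@H]2[C@@H]3C(=O)O | intermediate
40 | CNP0259985.1: 1β,12α-dihydroxy-3-oxo C19-gibberellin 19,10-lactone 7-oic acid | C=C1C[C@]23C[C@H]1[C@@H](O)C[C@H]2[C@]12OC(=O)[C@](C)(C(=O)C[C@H]1O)[C@H]2[C@@H]3C(=O)O | target

**Step count**
Total: 24 steps. Longest linear sequence: 23 steps (steps 1, 2 and 4–24 from 1 and 2; step 3 is a one-step side branch).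

**Three steps most likely to fail, each with a fallback**

Step 12 (selective reduction of the C12 ketone next to the C10 ketone). If the borohydride does not discriminate the two ketones, the fallback sets out from aldehyde 18 and never makes a diketone. SmI2 in THF/t-BuOH closes ring B by ketyl–enone coupling to give the 10-hydroxy-12-ketone F1. Its C10 hydroxyl is capped with TESCl/imidazole to give the 10-OTES 12-ketone F2. LiBH(s-Bu)3 then reduces the only remaining ketone to the 12α-hydroxy 10-OTES compound F3. TBSOTf/2,6-lutidine gives the 12α-OTBS 10-OTES compound F4. PPTS in MeOH removes the secondary triethylsilyl group selectively to give the 12α-OTBS 10-alcohol F5. Dess–Martin oxidation of F5 comes back to the route at ketone 21.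

Step 18 (hydroboration of the allyl group in the presence of the C16 methylene). If borane selectivity is insufficient, the fallback sets out from propionate 30 and oxidises the terminal vinyl group directly to the aldehyde. An aldehyde-selective Wacker oxidation is used (PdCl2(PhCN)2, CuCl2, AgNO2, O2, t-BuOH/MeNO2, rt), under which 1,1-disubstituted alkenes are inert. It comes back to the route at aldehyde 33 and makes no new compound.

Step 20 (tandem Michael–aldol in the presence of an enolisable aldehyde). If the cascade gives aldehyde self-condensation, the fallback sets out from alcohol 32 and runs the two ring closures separately. The primary alcohol is masked with TESCl/imidazole as the 3-OTES propionate F6. KN(SiMe3)2 in THF at −78 °C then effects the Michael addition alone to give the 3-OTES 19,10-lactone F7. PPTS in MeOH frees the lactone primary alcohol F8. Dess–Martin oxidation gives aldehyde 34, now isolated. Ring A is closed under equilibrating conditions (DBU, THF, rt) by the same aldol that is known to be reversible and ring-closed-favoured in 3-hydroxy gibberellins. This comes back to the route at hydroxy lactone 35.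

**Further compounds**
F1 | step 12 | 10-hydroxy-12-ketone tricyclic TMSE ester (C10 and C6 epimers) | C=C1C[C@]23C[C@H]1C(=O)C[C@H]2C(O)CC3C(=O)OCC[Si](C)(C)C
F2 | step 12 | 10-OTES 12-ketone tricyclic TMSE ester | C=C1C[C@]23C[C@H]1C(=O)C[C@H]2C(O[Si](CC)(CC)CC)CC3C(=O)OCC[Si](C)(C)C
F3 | step 12 | 12α-hydroxy 10-OTES tricyclic TMSE ester | C=C1C[C@]23C[C@H]1[C@@H](O)C[C@H]2C(O[Si](CC)(CC)CC)CC3C(=O)OCC[Si](C)(C)C
F4 | step 12 | 12α-OTBS 10-OTES tricyclic TMSE ester | C=C1C[C@]23C[C@H]1[C@@H](O[Si](C)(C)C(C)(C)C)C[C@H]2C(O[Si](CC)(CC)CC)CC3C(=O)OCC[Si](C)(C)C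
F5 | step 12 | 12α-OTBS 10-alcohol tricyclic TMSE ester | C=C1C[C@]23C[C@H]1[C@@H](O[Si](C)(C)C(C)(C)C)C[C@H]2C(O)CC3C(=O)OCC[Si](C)(C)C
F0 | step 18 | none | none
F6 | step 20 | 3-OTES ether of 32 | C=C1C[C@]23C[C@H]1[C@@H](O[Si](C)(C)C(C)(C)C)C[C@H]2[C@](OC(=O)CC)(CCCO[Si](CC)(CC)CC)C=C3C(=O)OCC[Si](C)(C)C
F7 | step 20 | 19,10-lactone Michael adduct with 3-OTES propyl arm | C=C1C[C@]23C[C@H]1[C@@H](O[Si](C)(C)C(C)(C)C)C[C@H]2[C@@]4(CCCO[Si](CC)(CC)CC)OC(=O)C(C)[C@H]4C3C(=O)OCC[Si](C)(C)C
F8 | step 20 | 19,10-lactone Michael adduct with 3-hydroxypropyl arm | C=C1C[C@]23C[C@H]1[C@@H](O[Si](C)(C)C(C)(C)C)C[C@H]2[C@@]4(CCCO)OC(=O)C(C)[C@H]4C3C(=O)OCC[Si](C)(C)C
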